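**Assumptions:** (i) dimethyl furan-3,4-dicarboxylate, 4-bromo-2-methoxyphenol (4-bromoguaiacol) and 4-hydroxy-3-methoxyphenylboronic acid pinacol ester are taken as catalogue chemicals; (ii) the ATH catalyst antipode in Step 3 is the one that gives the (S)-lactone, predicted to be (R,R)-TsDPEN and to be confirmed on the first batch.

## Retrosynthetic overview

1. Target ⇐ fluoride desilylation and LiBH4 opening of a cis-fused furofuranone; the lactone C=O becomes the CH2OH and the lactone O–CH(Ar) becomes the (R)-carbinol.
2. Furofuranone ⇐ convex-face Rh-catalysed conjugate arylation of a bicyclic β-alkoxy-enoate lactone, which sets oxolane C2 (aryl) and C3 (H).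
3. β-Alkoxy-enoate ⇐ partial, face-selective dearomative hydrogenation of a furan-fused aryl lactone; the benzylic centre sets oxolane C4.
4. Furan-fused lactone ⇐ asymmetric transfer hydrogenation/lactonisation of a keto ester made by mono-arylation of symmetric dimethyl furan-3,4-dicarboxylate.
5. Ring order: the oxolane is bought as the furan; the lactone ring is built second as a temporary stereocontrol tether and opened in the penultimate step.

## Route

**Step 1**
Reactants: 1, 4-bromo-2-methoxyphenol
Product: 2, (4-bromo-2-methoxyphenoxy)triisopropylsilane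
Conditions: TIPSCl, imidazole, DMF, rt
Reagents that add atoms: triisopropylsilyl chloride, CC(C)[Si](Cl)(C(C)C)C(C)C
Why: Standard imidazole-promoted phenol silylation; TIPS survives ArLi, hydrogenation, mild base and hydride, and is removed at the end with fluoride, without acid or hydrogenolysis.

**Step 2**
Reactants: 2, aryl bromide; 3, dimethyl furan-3,4-dicarboxylate
Product: 4, methyl 4-[3-methoxy-4-(triisopropylsilyloxy)benzoyl]furan-3-carboxylate
Conditions: 2, n-BuLi, THF, −78 °C; cannulate into 3 (1.5 equiv), THF, −78 °C; AcOH quench at −78 °C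
Reagents that add atoms: none beyond reactants 2 and 3
Why: Br/Li exchange followed by nucleophilic acyl substitution at one of the two equivalent esters; the lithium hemiketal, chelated by the neighbouring ester, persists at −78 °C, so inverse addition and a cold quench stop at the mono-ketone (symmetry-breaking mono-acylation).

**Step 3**
Reactants: 4, keto ester
Product: 5, (3S)-3-[3-methoxy-4-(triisopropylsilyloxy)phenyl]-1H,3H-furo[3,4-c]furan-1-one (aromatic furan fused to a γ-lactone)
Conditions: RuCl(p-cymene)[(R,R)-TsDPEN] (1 mol%), HCO2H/Et3N 5:2, DMF, 40 °C; then cat. DBU, PhMe, 50 °C if lactonisation is incomplete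
Reagents that add atoms: none
Why: Noyori–Ikariya asymmetric transfer hydrogenation of an ortho-ester diaryl ketone (the twisted furyl ester ring plays the non-aryl role) sets the carbinol, which closes onto the adjacent ester as in 3-arylphthalide synthesis.

**Step 4 (key step)**
Reactants: 5, furan-fused lactone
Product: 6, (3R,3aR)-3-[3-methoxy-4-(triisopropylsilyloxy)phenyl]-3a,4-dihydro-1H,3H-furo[3,4-c]furan-1-one (C6=C6a retained; H-3 and H-3a cis, aryl trans to H-3a)
Conditions: H2 (1 atm), 5% Rh/Al2O3, EtOAc, rt, stopped at 1.0 equiv H2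
Reagents that add atoms: none
Why: Partial hydrogenation of a 3-acylfuran saturates the isolated enol-ether C=C and leaves the push–pull β-alkoxy-enoate C=C (as in 3-furoate → 4,5-dihydro-3-furoate); H2 adds to the face of the flat bicycle opposite the C3 aryl, setting C3a, and Rh is used to avoid benzylic C–O hydrogenolysis.

**Step 5**
Reactants: 6, β-alkoxy-enoate lactone; 7, 4-hydroxy-3-methoxyphenylboronic acid pinacol ester
Product: 8, (3R,3aR,6S,6aS)-6-(4-hydroxy-3-methoxyphenyl)-3-[3-methoxy-4-(triisopropylsilyloxy)phenyl]tetrahydro-1H,3H-furo[3,4-c]furan-1-one (cis-fused; 6-aryl exo, 3-aryl endo)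
Conditions: [Rh(OH)(cod)]2 (3 mol%), 7 (2.5 equiv), Et3N (1 equiv), dioxane/H2O 10:1, 60 °C
Reagents that add atoms: boronate 7, COc1cc(B2OC(C)(C)C(C)(C)O2)ccc1O
Why: Proposed new method: Hayashi–Miyaura Rh(I) 1,4-arylation extended to a β-alkoxy α-alkylidene lactone; aryl–Rh adds to the O-bearing β-carbon of the s-cis-locked enoate from the convex face (the H-3a face, anti to the endo aryl), water protonates the oxa-π-allyl rhodium faster than β-alkoxide elimination because the ring C–O bond lies near the enolate nodal plane, and protonation at C6a can only give the cis-fused 5,5 system; closest known reactions are Rh/Pd arylboron additions to chromones, 2,3-dihydro-4-pyranones and α-methylene lactones.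

**Step 6**
Reactants: 8, furofuranone
Product: 9, 4-[(2S,3R,4R)-3-(hydroxymethyl)-4-[(R)-hydroxy(3-methoxy-4-(triisopropylsilyloxy)phenyl)methyl]oxolan-2-yl]-2-methoxyphenol
Conditions: LiBH4 (4 equiv), THF, 0 °C → rt; sat. NH4Cl
Reagents that add atoms: none
Why: LiBH4 reduction of a γ-lactone to the 1,4-diol; no C–O bond at a stereocentre is broken, so all four centres are retained, and the silyl ether and benzylic ethers are untouched.

**Step 7**
Reactants: 9, mono-TIPS ether
Product: 10, target
Conditions: TBAF/AcOH (1.2 equiv each), THF, 0 °C; pH 7 work-up, Et3N-deactivated silica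
Reagents that add atoms: none
Why: Buffered fluoride desilylation of an aryl silyl ether; it avoids acid, which would cyclise the p-hydroxybenzylic alcohol to a furofuran, and avoids hydrogenolysis.

## Compound list

1 | 4-bromo-2-methoxyphenol | COc1cc(Br)ccc1O | starting material
2 | (4-bromo-2-methoxyphenoxy)triisopropylsilane | COc1cc(Br)ccc1O[Si](C(C)C)(C(C)C)C(C)C | intermediate
3 | dimethyl furan-3,4-dicarboxylate | COC(=O)c1cocc1C(=O)OC | starting material
4 | methyl 4-[3-methoxy-4-(triisopropylsilyloxy)benzoyl]furan-3-carboxylate | COC(=O)c1cocc1C(=O)c1ccc(O[Si](C(C)C)(C(C)C)C(C)C)c(OC)c1 | intermediate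
5 | (3S)-3-[3-methoxy-4-(triisopropylsilyloxy)phenyl]-1H,3H-furo[3,4-c]furan-1-one | O=C1O[C@@H](c2ccc(O[Si](C(C)C)(C(C)C)C(C)C)c(OC)c2)c2cocc12 | intermediate
6 | (3R,3aR)-3-[3-methoxy-4-(triisopropylsilyloxy)phenyl]-3a,4-dihydro-1H,3H-furo[3,4-c]furan-1-one | O=C1O[C@@H](c2ccc(O[Si](C(C)C)(C(C)C)C(C)C)c(OC)c2)[C@H]2COC=C12 | intermediate
7 | 4-hydroxy-3-methoxyphenylboronic acid pinacol ester | COc1cc(B2OC(C)(C)C(C)(C)O2)ccc1O | starting material
8 | (3R,3aR,6S,6aS)-6-(4-hydroxy-3-methoxyphenyl)-3-[3-methoxy-4-(triisopropylsilyloxy)phenyl]tetrahydro-1H,3H-furo[3,4-c]furan-1-one | O=C1O[C@@H](c2ccc(O[Si](C(C)C)(C(C)C)C(C)C)c(OC)c2)[C@H]2CO[C@H](c3ccc(O)c(OC)c3)[C@@H]12 | intermediate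
9 | 4-[(2S,3R,4R)-3-(hydroxymethyl)-4-[(R)-hydroxy(3-methoxy-4-(triisopropylsilyloxy)phenyl)methyl]oxolan-2-yl]-2-methoxyphenol | COc1cc([C@H]2OC[C@H]([C@@H](O)c3ccc(O[Si](C(C)C)(C(C)C)C(C)C)c(OC)c3)[C@@H]2CO)ccc1O | intermediate
10 | 4-[(2S,3R,4R)-4-[(R)-hydroxy(4-hydroxy-3-methoxyphenyl)methyl]-3-(hydroxymethyl)oxolan-2-yl]-2-methoxyphenol | COc1cc([C@H]2OC[C@H]([C@@H](O)c3ccc(O)c(OC)c3)[C@@H]2CO)ccc1O | target

## Step count and risks

Total steps: 7. Longest linear sequence: 7 (from 4-bromo-2-methoxyphenol).

Three steps most likely to fail: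

1. **Step 5, Rh conjugate arylation of the vinylogous carbonate.** The acceptor may be too unreactive, or the aryl boronate may protodeboronate first. Fallback: add the aryl as a cuprate (TIPS-protected ArMgBr/CuI) with deliberate addition–elimination to the ring-opened α-arylidene lactone carrying a free CH2OH. Then re-close the oxolane by thermodynamic oxa-Michael addition, which gives the 2,3-trans (exo-aryl) cis-fused furofuranone.

2. **Step 4, partial dearomative hydrogenation.** Risks are over-reduction to the tetrahydro compound, hydrogenolysis of the benzylic lactone C–O, and imperfect facial control. Fallback: install the second aryl on the furan first by Pd-catalysed C–H arylation next to the acyl-bearing carbon and hydrogenate exhaustively over Rh (all-cis, no need to stop halfway). Then invert the 2-aryl centre by base-triggered quinone-methide ring-opening and re-closure, which only the free-phenol aryl can undergo, to reach the exo isomer.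

3. **Step 3, ATH and closure of the strained 3,4-fused furan lactone.** The lactone may close sluggishly, or the ee may be modest for this diaryl ketone. Fallback: hydrogenate keto ester 4 first to the racemic 4-aroyl-4,5-dihydrofuran-3-carboxylate, whose α-stereocentre is labile. Then set both the carbinol and the adjacent ring centre in one base-assisted dynamic-kinetic-resolution ATH; lactonisation to 6 is then strain-free.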